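A direct plan would make two complete isoflavones by the same sequence (Friedel–Crafts acylation of a phenol with an arylacetic acid in BF3·OEt2, then ring closure with DMF/MsCl): 8-hydroxy-5,7-dimethoxy-3-(4-methoxyphenyl)chromen-4-one A1 and 8-chloro-3-(4-iodophenyl)-5,7-dimethoxychromen-4-one A2. It would join them by a copper-catalysed Ullmann C–O coupling (CuI, picolinic acid, K3PO4) to pentamethyl ether A3 and cleave the methyl ethers with BBr3.
Weak point 1, the Ullmann ether coupling of A1 with A2: the phenol is flanked by a methoxy group and the ring oxygen, both partners are finished, base-sensitive pyranones heated with phosphate in DMSO, and this single late union carries the material of both branches.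
Weak point 2, the acylation and formylative ring closure that gives A1: it would run on an unprotected, air-sensitive catechol in hot neat BF3·OEt2 and then with MsCl/DMF, so the acylation site, partial demethylation and reaction at the second hydroxyl are all uncertain.
Weak point 3, the separate annulation that gives A2: the same three-bond ring construction would be repeated on an unrelated substrate only to carry an iodine atom that is discarded in the coupling, so the two rings C are built in parallel runs that share nothing.

**Retrosynthetic overview**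
Both pyranone rings (ring C of each unit) are cut at O1–C2 and, through a retro 1,2-aryl shift, at C3–C1', which leads back to the acyclic bis-chalcone 11 in which each ring B still sits on the carbon that becomes C2.
The diaryl ether (C8 of ring A of the genistein unit to C4' of ring B of the chlorinated unit) is made first, on small fragments, by metal-free SNAr on 4-fluorobenzaldehyde; the formyl group that activates the fluoride later becomes C2 of the chlorinated isoflavone, which is possible only because ring B moves to C3 in the key step.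
Order of ring formation: rings A and B are bought, no ring is closed before step 7, and both rings C then form together in one flask.
This avoids the hindered late copper coupling (the ether exists before any ring C) and the two separate annulations (one twofold rearrangement and cyclisation; each ketone has a single ortho hydroxyl, which fixes Cl and the aryloxy group at C8).

Key step: step 7

Assumption: 2-hydroxy-4,6-dimethoxybenzaldehyde 1 and 2-chloro-3,5-dimethoxyphenol 9 are taken as purchasable; the target has no stereocentre, and bis-acetal 12 is handled as a mixture of diastereomers.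

Step 1
Reactants: 1 2-hydroxy-4,6-dimethoxybenzaldehyde
Product: 3 3,5-dimethoxybenzene-1,2-diol, via aryl formate 2 (not isolated)
Conditions: 30% H2O2, NaOH, H2O/THF, 0 °C to rt, N2; then aq. HCl
Reagents that add atoms: hydrogen peroxide, OO
Why: Dakin oxidation, in which hydroperoxide adds to the aldehyde, the electron-rich ortho-hydroxyaryl group migrates to oxygen and the formate is saponified in the flask to the catechol; no stereocentre is formed.

Step 2
Reactants: 3 3,5-dimethoxybenzene-1,2-diol
Product: 4 1-(2,3-dihydroxy-4,6-dimethoxyphenyl)ethan-1-one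
Conditions: AcOH, BF3·OEt2 (neat), 80 °C, Ar; then H2O
Reagents that add atoms: acetic acid, CC(=O)O
Why: BF3-mediated Friedel–Crafts (Fries-type) ortho-acylation at C6, the only free position next to a hydroxyl, which should give the chelated ortho-hydroxy ketone and leave the hydroxyl between OH and OMe free for the later ether formation; no stereocentre is formed.

Step 3
Reactants: 4 1-(2,3-dihydroxy-4,6-dimethoxyphenyl)ethan-1-one; 5 4-(benzyloxy)benzaldehyde
Product: 6 (2E)-3-[4-(benzyloxy)phenyl]-1-(2,3-dihydroxy-4,6-dimethoxyphenyl)prop-2-en-1-one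
Conditions: KOH (50% aq.), EtOH, rt, Ar; then aq. HCl
Reagents that add atoms: none
Why: Claisen–Schmidt condensation, in which the methyl ketone enolate adds to the non-enolisable aldehyde and E1cB dehydration should give the conjugated enone with the thermodynamically favoured E geometry; no stereocentre is formed.

Step 4
Reactants: 6 (2E)-3-[4-(benzyloxy)phenyl]-1-(2,3-dihydroxy-4,6-dimethoxyphenyl)prop-2-en-1-one; 7 4-fluorobenzaldehyde
Product: 8 4-(3-{(2E)-3-[4-(benzyloxy)phenyl]prop-2-enoyl}-2-hydroxy-4,6-dimethoxyphenoxy)benzaldehyde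
Conditions: K2CO3, DMF, 80 °C, Ar; then aq. NH4Cl
Reagents that add atoms: none
Why: SNAr, in which the 3'-phenoxide (not chelated and not conjugated to the ketone) displaces fluoride para to the formyl group through a Meisenheimer adduct, a metal-free reaction that tolerates 2,6-disubstituted phenoxides, while the hydrogen-bonded 2'-hydroxyl should stay untouched; no stereocentre is formed.

Step 5
Reactants: 9 2-chloro-3,5-dimethoxyphenol
Product: 10 1-(3-chloro-2-hydroxy-4,6-dimethoxyphenyl)ethan-1-one
Conditions: AcOH, BF3·OEt2 (neat), 80 °C, Ar; then H2O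
Reagents that add atoms: acetic acid, CC(=O)O
Why: BF3-mediated Friedel–Crafts ortho-acylation, in which the single hydroxyl of 9 directs the acetyl group to C6, so that chlorine ends next to the hydroxyl that will become the ring oxygen; no stereocentre is formed.

Step 6
Reactants: 8 4-(3-{(2E)-3-[4-(benzyloxy)phenyl]prop-2-enoyl}-2-hydroxy-4,6-dimethoxyphenoxy)benzaldehyde; 10 1-(3-chloro-2-hydroxy-4,6-dimethoxyphenyl)ethan-1-one
Product: 11 (2E)-3-[4-(3-{(2E)-3-[4-(benzyloxy)phenyl]prop-2-enoyl}-2-hydroxy-4,6-dimethoxyphenoxy)phenyl]-1-(3-chloro-2-hydroxy-4,6-dimethoxyphenyl)prop-2-en-1-one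
Conditions: KOH (50% aq.), EtOH, rt, Ar; then aq. HCl
Reagents that add atoms: none
Why: Claisen–Schmidt condensation of the enolate of 10 with the aryl aldehyde of 8, which has no enolisable ketone left because its acetyl group was used in step 3, so that self-condensation is excluded and the second E enone should form; no stereocentre is formed.

Step 7
Reactants: 11 (2E)-3-[4-(3-{(2E)-3-[4-(benzyloxy)phenyl]prop-2-enoyl}-2-hydroxy-4,6-dimethoxyphenoxy)phenyl]-1-(3-chloro-2-hydroxy-4,6-dimethoxyphenyl)prop-2-en-1-one
Product: 13 3-[4-({3-[4-(benzyloxy)phenyl]-5,7-dimethoxy-4-oxo-4H-chromen-8-yl}oxy)phenyl]-8-chloro-5,7-dimethoxy-4H-chromen-4-one, via bis-acetal 12 (not isolated)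
Conditions: Tl(NO3)3·3H2O (2.3 equiv), MeOH/HC(OMe)3, rt; then 10% aq. HCl, 60 °C
Reagents that add atoms: none
Why: Trivalent thallium adds to each enone C=C with methanol entering at the benzylic β-carbon, the ring B aryl group then shifts from Cβ to Cα through a bridged phenonium ion as monovalent thallium leaves, and methanol traps the oxocarbenium ion, so that both enones of 11 become 2-aryl-3,3-dimethoxypropan-1-ones in bis-acetal 12 (a mixture of diastereomers whose two stereocentres are erased in the next event). The closest known reaction is the Tl(NO3)3 oxidative rearrangement of 2'-hydroxychalcones to isoflavones, the laboratory counterpart of the aryl migration of isoflavone biosynthesis, here run twice on one molecule. On acidification each chelated 2'-hydroxyl attacks the oxocarbenium ion formed from its acetal (6-exo-trig) and loss of methanol aromatises the pyranone, so both rings C close in the same flask and no stereocentre remains. The step needs aryl migration to win over aurone formation and ring oxidation: both migrating rings carry a para oxygen donor (benzyloxy, aryloxy), and the hydroxyls are deactivated by hydrogen bonding to the ketones. The regiochemistry of both ring closures is fixed by the substrate, since each ketone has only one ortho hydroxyl (the other ortho position is OMe), which places chlorine and the aryloxy group at C8 of their units.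

Step 8
Reactants: 13 3-[4-({3-[4-(benzyloxy)phenyl]-5,7-dimethoxy-4-oxo-4H-chromen-8-yl}oxy)phenyl]-8-chloro-5,7-dimethoxy-4H-chromen-4-one
Product: 14 8-chloro-3-[4-({5,7-dihydroxy-3-(4-hydroxyphenyl)-4-oxo-4H-chromen-8-yl}oxy)phenyl]-5,7-dihydroxy-4H-chromen-4-one
Conditions: BBr3 (excess), CH2Cl2, −78 °C to rt; then MeOH, H2O
Reagents that add atoms: none
Why: Lewis-acid cleavage of the four aryl methyl ethers and the benzyl ether, in which BBr3 coordinates each ether oxygen and bromide removes the methyl or benzyl group by SN2, while the diaryl ether, the aryl chloride and both pyranones should be inert; the product is achiral.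

**Compound list**
1 | 2-hydroxy-4,6-dimethoxybenzaldehyde | COc1cc(O)c(C=O)c(OC)c1 | starting material
2 | 2-hydroxy-4,6-dimethoxyphenyl formate | COc1cc(O)c(OC=O)c(OC)c1 | intermediate
3 | 3,5-dimethoxybenzene-1,2-diol | COc1cc(O)c(O)c(OC)c1 | intermediate
4 | 1-(2,3-dihydroxy-4,6-dimethoxyphenyl)ethan-1-one | CC(=O)c1c(O)c(O)c(OC)cc1OC | intermediate
5 | 4-(benzyloxy)benzaldehyde | O=Cc1ccc(OCc2ccccc2)cc1 | starting material
6 | (2E)-3-[4-(benzyloxy)phenyl]-1-(2,3-dihydroxy-4,6-dimethoxyphenyl)prop-2-en-1-one | COc1cc(OC)c(C(=O)/C=C/c2ccc(OCc3ccccc3)cc2)c(O)c1O | intermediate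
7 | 4-fluorobenzaldehyde | O=Cc1ccc(F)cc1 | starting material
8 | 4-(3-{(2E)-3-[4-(benzyloxy)phenyl]prop-2-enoyl}-2-hydroxy-4,6-dimethoxyphenoxy)benzaldehyde | COc1cc(OC)c(C(=O)/C=C/c2ccc(OCc3ccccc3)cc2)c(O)c1Oc1ccc(C=O)cc1 | intermediate
9 | 2-chloro-3,5-dimethoxyphenol | COc1cc(O)c(Cl)c(OC)c1 | starting material
10 | 1-(3-chloro-2-hydroxy-4,6-dimethoxyphenyl)ethan-1-one | CC(=O)c1c(O)c(Cl)c(OC)cc1OC | intermediate
11 | (2E)-3-[4-(3-{(2E)-3-[4-(benzyloxy)phenyl]prop-2-enoyl}-2-hydroxy-4,6-dimethoxyphenoxy)phenyl]-1-(3-chloro-2-hydroxy-4,6-dimethoxyphenyl)prop-2-en-1-one | COc1cc(OC)c(C(=O)/C=C/c2ccc(OCc3ccccc3)cc2)c(O)c1Oc1ccc(/C=C/C(=O)c2c(O)c(Cl)c(OC)cc2OC)cc1 | intermediate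
12 | 2-[4-(benzyloxy)phenyl]-1-[3-(4-{1-(3-chloro-2-hydroxy-4,6-dimethoxyphenyl)-3,3-dimethoxy-1-oxopropan-2-yl}phenoxy)-2-hydroxy-4,6-dimethoxyphenyl]-3,3-dimethoxypropan-1-one (mixture of diastereomers) | COc1cc(OC)c(C(=O)C(C(OC)OC)c2ccc(OCc3ccccc3)cc2)c(O)c1Oc1ccc(C(C(OC)OC)C(=O)c2c(O)c(Cl)c(OC)cc2OC)cc1 | intermediate
13 | 3-[4-({3-[4-(benzyloxy)phenyl]-5,7-dimethoxy-4-oxo-4H-chromen-8-yl}oxy)phenyl]-8-chloro-5,7-dimethoxy-4H-chromen-4-one | COc1cc(OC)c2c(=O)c(-c3ccc(OCc4ccccc4)cc3)coc2c1Oc1ccc(-c2coc3c(Cl)c(OC)cc(OC)c3c2=O)cc1 | intermediate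
14 | 8-chloro-3-[4-({5,7-dihydroxy-3-(4-hydroxyphenyl)-4-oxo-4H-chromen-8-yl}oxy)phenyl]-5,7-dihydroxy-4H-chromen-4-one | O=c1c(-c2ccc(Oc3c(O)cc(O)c4c(=O)c(-c5ccc(O)cc5)coc34)cc2)coc2c(Cl)c(O)cc(O)c12 | target

Total step count: 8. Longest linear sequence: 7 (steps 1, 2, 3, 4, 6, 7, 8).

**Steps most likely to fail**

Step 7. A free 2'-hydroxyl may cyclise onto the thallated enone (aurone pathway), or trivalent thallium may oxidise the tetra-oxygenated ring A of the genistein unit before the aryl shift, so that only one of the two enones rearranges cleanly. The fallback sets out from 11: both chalcones would be closed with NaOAc in refluxing EtOH to bis-flavanone F1, which has neither a free phenol nor an enone. The 2,3-aryl shift of flavanones with PhI(OH)OTs in MeCN at reflux (α-iodanylation of each ketone, aryl migration from C2 to C3, loss of a proton) should then give 13, where the fallback rejoins the route.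

Step 4. Under carbonate in hot DMF the 2'-hydroxychalcone may isomerise to its flavanone, oligomerise by oxa-Michael addition, or be arylated at the chelated hydroxyl. The fallback sets out from 6: it would be isomerised on purpose (NaOAc, EtOH, reflux) to hydroxyflavanone F2, whose single free 8-hydroxyl would be arylated with 7 (K2CO3, DMF) to flavanone aldehyde F3. Under the KOH/EtOH conditions of step 6, F3 should open by E1cB to chalcone 8 in the flask and condense with 10, so the fallback rejoins the route at 8.

Step 3. The electron-rich catechol dianion may be oxidised by traces of air, and the doubly deprotonated ketone may enolise too slowly for the aldol addition. The fallback sets out from 4: SNAr with 7 (K2CO3, DMF) would come first and give keto aldehyde F4, whose aldehyde would be masked as dimethyl acetal F5 (HC(OMe)3, cat. TsOH, MeOH) so that the ketone cannot condense with its own formyl group. Claisen–Schmidt condensation of F5 with 5 (KOH, EtOH) would give chalcone acetal F6, and dilute HCl in the work-up should release the aldehyde and return to the route at 8.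

**Further compounds**
F1 | step 7 | 2-[4-(benzyloxy)phenyl]-8-[4-(8-chloro-5,7-dimethoxy-4-oxochroman-2-yl)phenoxy]-5,7-dimethoxychroman-4-one (mixture of diastereomers) | COc1cc(OC)c2C(=O)CC(c3ccc(OCc4ccccc4)cc3)Oc2c1Oc1ccc(cc1)C1CC(=O)c2c(OC)cc(OC)c(Cl)c2O1
F2 | step 4 | 2-[4-(benzyloxy)phenyl]-8-hydroxy-5,7-dimethoxychroman-4-one (racemic) | COc1cc(OC)c2C(=O)CC(c3ccc(OCc4ccccc4)cc3)Oc2c1O
F3 | step 4 | 4-({2-[4-(benzyloxy)phenyl]-5,7-dimethoxy-4-oxochroman-8-yl}oxy)benzaldehyde (racemic) | COc1cc(OC)c2C(=O)CC(c3ccc(OCc4ccccc4)cc3)Oc2c1Oc1ccc(C=O)cc1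
F4 | step 3 | 4-(3-acetyl-2-hydroxy-4,6-dimethoxyphenoxy)benzaldehyde | CC(=O)c1c(O)c(Oc2ccc(C=O)cc2)c(OC)cc1OC
F5 | step 3 | 1-{3-[4-(dimethoxymethyl)phenoxy]-2-hydroxy-4,6-dimethoxyphenyl}ethan-1-one | CC(=O)c1c(O)c(Oc2ccc(C(OC)OC)cc2)c(OC)cc1OC
F6 | step 3 | (2E)-3-[4-(benzyloxy)phenyl]-1-{3-[4-(dimethoxymethyl)phenoxy]-2-hydroxy-4,6-dimethoxyphenyl}prop-2-en-1-one | COc1cc(OC)c(C(=O)/C=C/c2ccc(OCc3ccccc3)cc2)c(O)c1Oc1ccc(C(OC)OC)cc1
A1 | direct plan | 8-hydroxy-5,7-dimethoxy-3-(4-methoxyphenyl)-4H-chromen-4-one | COc1ccc(-c2coc3c(O)c(OC)cc(OC)c3c2=O)cc1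
A2 | direct plan | 8-chloro-3-(4-iodophenyl)-5,7-dimethoxy-4H-chromen-4-one | COc1cc(OC)c2c(=O)c(-c3ccc(I)cc3)coc2c1Cl
A3 | direct plan | 8-chloro-3-[4-({5,7-dimethoxy-3-(4-methoxyphenyl)-4-oxo-4H-chromen-8-yl}oxy)phenyl]-5,7-dimethoxy-4H-chromen-4-one | COc1ccc(-c2coc3c(Oc4ccc(-c5coc6c(Cl)c(OC)cc(OC)c6c5=O)cc4)c(OC)cc(OC)c3c2=O)cc1
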